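**Strategy.** The 2H-pyran ring is disconnected at C4–C4a and O1–C2, revealing a phenol and 3-methylbut-2-enal. The key step is a formal [3+3] annulation: the carbon of ring A (the benzene ring of the chromene) ortho to the phenol oxygen condenses with the aldehyde carbon, and the resulting ortho-quinone methide closes by oxa-6π electrocyclization, so both bonds form in one operation. It exploits the O1–C8a=C4a phenol unit of ring A as a C,O-bisnucleophile. The precursor is a fully substituted methyl 2,6-dihydroxybenzoate: its ester, at the future C8 between the two oxygens, leaves a single aromatic C–H on ring A and is removed last by decarboxylation.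

Key step: step 6

Remark: the target has no stereocentre and no stereogenic double bond, so no configuration has to be set; benzoate numbering is used for compounds 1, 3, 4 and 9, chromene numbering from compound 12 on.

**Step 1**
Reactants: 1 methyl 2,4,6-trihydroxybenzoate; 2 1-bromo-3-methylbut-2-ene (prenyl bromide)
Product: 3 methyl 2,4,6-trihydroxy-3-(3-methylbut-2-en-1-yl)benzoate
Conditions: 2 (1.0 equiv), DBU, THF, 0 °C to rt
Reagents that add atoms: prenyl bromide (2), CC(C)=CCBr
Why: C-alkylation of an acylphloroglucinol-type phenoxide with an allylic bromide (known mono-C-prenylation of phloroglucinol esters and ketones); the two free ring positions are equivalent, so one C-prenyl regioisomer should form, and the limiting bromide curbs double alkylation.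

**Step 2**
Reactants: 3 methyl 2,4,6-trihydroxy-3-(3-methylbut-2-en-1-yl)benzoate
Product: 4 methyl 2,6-dihydroxy-3-(3-methylbut-2-en-1-yl)-4-[(trifluoromethanesulfonyl)oxy]benzoate
Conditions: PhNTf2 (1.05 equiv), Et3N, CH2Cl2, 0 °C to rt
Reagents that add atoms: N-phenylbis(trifluoromethanesulfonimide), O=S(=O)(N(c1ccccc1)S(=O)(=O)C(F)(F)F)C(F)(F)F
Why: Chemoselective aryl triflate formation: the 4-OH para to the ester is the most acidic hydroxyl, whereas both ortho hydroxyls are hydrogen-bonded to the ester, so one equivalent of the mild triflyl donor should sulfonylate the 4-OH alone.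

**Step 3**
Reactants: 5 1-benzofuran-6-ol
Product: 6 (1-benzofuran-6-yloxy)tri(propan-2-yl)silane
Conditions: TIPSCl, imidazole, DMF, rt
Reagents that add atoms: chlorotri(propan-2-yl)silane, CC(C)[Si](Cl)(C(C)C)C(C)C
Why: Routine silylation of a phenol; the bulky silyl ether masks the benzofuran phenol through the organolithium, coupling and annulation steps.

**Step 4**
Reactants: 6 (1-benzofuran-6-yloxy)tri(propan-2-yl)silane
Product: 8 4,4,5,5-tetramethyl-2-{6-[tri(propan-2-yl)silyloxy]-1-benzofuran-2-yl}-1,3,2-dioxaborolane, via 2-lithiobenzofuran 7 (not isolated)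
Conditions: n-BuLi, THF, −78 °C; then iPrOBpin, −78 °C to rt
Reagents that add atoms: 2-isopropoxy-4,4,5,5-tetramethyl-1,3,2-dioxaborolane, CC(C)OB1OC(C)(C)C(C)(C)O1
Why: Deprotonation of the benzofuran at C2, its most acidic position, and trapping of the aryllithium with a borate ester (lithiation–borylation); the pinacol ester is chosen because it resists protodeboronation better than the free boronic acid.

**Step 5**
Reactants: 4 methyl 2,6-dihydroxy-3-(3-methylbut-2-en-1-yl)-4-[(trifluoromethanesulfonyl)oxy]benzoate; 8 4,4,5,5-tetramethyl-2-{6-[tri(propan-2-yl)silyloxy]-1-benzofuran-2-yl}-1,3,2-dioxaborolane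
Product: 9 methyl 2,6-dihydroxy-3-(3-methylbut-2-en-1-yl)-4-{6-[tri(propan-2-yl)silyloxy]-1-benzofuran-2-yl}benzoate
Conditions: Pd(OAc)2 (5 mol %), SPhos (10 mol %), K3PO4, THF/H2O, 50 °C
Reagents that add atoms: none
Why: Suzuki–Miyaura coupling of an aryl triflate with a heteroaryl boronate; the electron-rich biaryl phosphine should allow oxidative addition next to the prenyl group at a temperature low enough to limit protodeboronation, and the triflate is meta to both phenolates, so their ionisation does not deactivate it.

**Step 6**
Reactants: 9 methyl 2,6-dihydroxy-3-(3-methylbut-2-en-1-yl)-4-{6-[tri(propan-2-yl)silyloxy]-1-benzofuran-2-yl}benzoate; 10 3-methylbut-2-enal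
Product: 12 methyl 7-hydroxy-2,2-dimethyl-6-(3-methylbut-2-en-1-yl)-5-{6-[tri(propan-2-yl)silyloxy]-1-benzofuran-2-yl}-2H-chromene-8-carboxylate, via ortho-quinone methide 11 (not isolated)
Conditions: 10 (2 equiv), ethylenediammonium diacetate (20 mol %), toluene, 110 °C
Reagents that add atoms: 3-methylbut-2-enal (10), CC(C)=CC=O
Why: The diamine salt converts 10 into an iminium ion that is attacked by C5 of 9 (ortho to the 6-OH, para to the 2-OH); loss of the amine gives ortho-quinone methide 11, a 1-oxatriene whose thermally allowed disrotatory oxa-6π electrocyclization forms the O–CMe2 bond and restores the aromatic ring. The closest known reaction is the amine-catalysed chromenylation of resorcinols and acylphloroglucinols with enals (Knoevenagel condensation/oxa-6π electrocyclization, a formal [3+3] annulation). The pyran ring closes by 6π electrocyclization of the oxatriene in which the dimethylvinyl group is cis to the ring carbonyl, the C–C bond having been made before by intermolecular condensation. No stereocentre is formed. The step needs regioselectivity on ring A and chemoselectivity between phenols: C5 is the only free aromatic position of ring A, because the ester occupies the carbon between the two hydroxyls and the prenyl group the other ortho site; only the 6-OH is adjacent to the new side chain; and the benzofuran phenol is silylated.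

**Step 7**
Reactants: 12 methyl 7-hydroxy-2,2-dimethyl-6-(3-methylbut-2-en-1-yl)-5-{6-[tri(propan-2-yl)silyloxy]-1-benzofuran-2-yl}-2H-chromene-8-carboxylate
Product: 15 cathafuran C, via desilylated methyl ester 13 (not isolated), via carboxylic acid 14 (not isolated)
Conditions: KOH, MeOH/H2O, reflux, Ar; then aq. HCl to pH 4, 50 °C
Reagents that add atoms: none
Why: Hot hydroxide should cleave the aryl silyl ether and saponify the ester, and the resulting 2-hydroxy-6-alkoxybenzoic acid, a vinylogous β-keto acid, should lose CO2 by ipso-protonation on acidification (saponification–decarboxylation known for resorcylate esters such as the cannabinoid acid esters); the chromene and prenyl alkenes are inert to these conditions.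

**Compound list**

1 | methyl 2,4,6-trihydroxybenzoate | COC(=O)c1c(O)cc(O)cc1O | starting material
2 | 1-bromo-3-methylbut-2-ene (prenyl bromide) | CC(C)=CCBr | starting material
3 | methyl 2,4,6-trihydroxy-3-(3-methylbut-2-en-1-yl)benzoate | COC(=O)c1c(O)cc(O)c(CC=C(C)C)c1O | intermediate
4 | methyl 2,6-dihydroxy-3-(3-methylbut-2-en-1-yl)-4-[(trifluoromethanesulfonyl)oxy]benzoate | COC(=O)c1c(O)cc(OS(=O)(=O)C(F)(F)F)c(CC=C(C)C)c1O | intermediate
5 | 1-benzofuran-6-ol | Oc1ccc2ccoc2c1 | starting material
6 | (1-benzofuran-6-yloxy)tri(propan-2-yl)silane | CC(C)[Si](Oc1ccc2ccoc2c1)(C(C)C)C(C)C | intermediate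
7 | {6-[tri(propan-2-yl)silyloxy]-1-benzofuran-2-yl}lithium (not isolated) | [Li]c1cc2ccc(O[Si](C(C)C)(C(C)C)C(C)C)cc2o1 | intermediate
8 | 4,4,5,5-tetramethyl-2-{6-[tri(propan-2-yl)silyloxy]-1-benzofuran-2-yl}-1,3,2-dioxaborolane | CC(C)[Si](Oc1ccc2cc(B3OC(C)(C)C(C)(C)O3)oc2c1)(C(C)C)C(C)C | intermediate
9 | methyl 2,6-dihydroxy-3-(3-methylbut-2-en-1-yl)-4-{6-[tri(propan-2-yl)silyloxy]-1-benzofuran-2-yl}benzoate | COC(=O)c1c(O)cc(-c2cc3ccc(O[Si](C(C)C)(C(C)C)C(C)C)cc3o2)c(CC=C(C)C)c1O | intermediate
10 | 3-methylbut-2-enal | CC(C)=CC=O | starting material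
11 | methyl 2-hydroxy-5-(3-methylbut-2-en-1-ylidene)-3-(3-methylbut-2-en-1-yl)-6-oxo-4-{6-[tri(propan-2-yl)silyloxy]-1-benzofuran-2-yl}cyclohexa-1,3-diene-1-carboxylate, dimethylvinyl group cis to the ring carbonyl (ortho-quinone methide, not isolated) | CC(C)=C/C=C1\C(=O)C(C(=O)OC)=C(O)C(CC=C(C)C)=C1c1cc2ccc(O[Si](C(C)C)(C(C)C)C(C)C)cc2o1 | intermediate
12 | methyl 7-hydroxy-2,2-dimethyl-6-(3-methylbut-2-en-1-yl)-5-{6-[tri(propan-2-yl)silyloxy]-1-benzofuran-2-yl}-2H-chromene-8-carboxylate | COC(=O)c1c(O)c(CC=C(C)C)c(-c2cc3ccc(O[Si](C(C)C)(C(C)C)C(C)C)cc3o2)c2C=CC(C)(C)Oc12 | intermediate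
13 | methyl 7-hydroxy-5-(6-hydroxy-1-benzofuran-2-yl)-2,2-dimethyl-6-(3-methylbut-2-en-1-yl)-2H-chromene-8-carboxylate (not isolated) | COC(=O)c1c(O)c(CC=C(C)C)c(-c2cc3ccc(O)cc3o2)c2C=CC(C)(C)Oc12 | intermediate
14 | 7-hydroxy-5-(6-hydroxy-1-benzofuran-2-yl)-2,2-dimethyl-6-(3-methylbut-2-en-1-yl)-2H-chromene-8-carboxylic acid (not isolated) | OC(=O)c1c(O)c(CC=C(C)C)c(-c2cc3ccc(O)cc3o2)c2C=CC(C)(C)Oc12 | intermediate
15 | cathafuran C, 5-(6-hydroxy-1-benzofuran-2-yl)-2,2-dimethyl-6-(3-methylbut-2-en-1-yl)-2H-chromen-7-ol | CC(C)=CCc1c(O)cc2c(c1-c1cc3ccc(O)cc3o1)C=CC(C)(C)O2 | target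

**Totals**

Total step count: 7.
Longest linear sequence: 5 steps (steps 1, 2, 5, 6, 7; the branch through steps 3, 4, 5, 6, 7 is equally long).

**Steps most likely to fail**

Step 6. The condensation may be slow at the hindered, hydrogen-bonded position next to the benzofuranyl group, so that self-condensation of the enal takes over. The fallback sets out from 9. O-Alkylation of the less hindered 6-OH with 3-chloro-3-methylbut-1-yne (CuCl2 cat., DBU, MeCN, 0 °C) should give the aryl propargyl ether methyl 2-hydroxy-6-[(2-methylbut-3-yn-2-yl)oxy]-3-(3-methylbut-2-en-1-yl)-4-{6-[tri(propan-2-yl)silyloxy]-1-benzofuran-2-yl}benzoate F1. Heating F1 in xylene at 140 °C should bring about the aryl propargyl ether Claisen rearrangement onto C5 (the only ortho C–H), enolisation, 1,5-hydrogen shift and oxa-6π closure. The fallback comes back to the route at 12.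

Step 7. Acyl substitution at the ester carbonyl, flanked on both sides and next to a phenolate, may stay incomplete, and the electron-rich phenolates may be oxidised during long heating in alkali. The fallback sets out from 12 and separates the events. Bu4NF in THF at 0 °C should give 13, which is isolated here. Sodium ethanethiolate (NaSEt) in DMF at 100 °C should then cleave the ester by substitution at the methyl carbon, which avoids attack at the hindered carbonyl. Acidification and gentle warming should take the carboxylate through 14 to 15, where the fallback rejoins the route; no compound outside the compound list is formed (F0).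

Step 5. Protodeboronation of the 2-benzofuranyl boronate in aqueous base may outrun oxidative addition and transmetalation at the ortho-prenylated triflate, whose phenols are ionised. The fallback sets out from 6. Lithiation as in step 4 (via 7) and quenching with Bu3SnCl should give tributyl{6-[tri(propan-2-yl)silyloxy]-1-benzofuran-2-yl}stannane F2. Stille coupling of F2 with 4 (Pd(PPh3)4, LiCl, 1,4-dioxane, 100 °C) runs under neutral conditions that leave the phenols un-ionised. The fallback comes back to the route at 9.

**Further compounds**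

F1 | step 6 | methyl 2-hydroxy-6-[(2-methylbut-3-yn-2-yl)oxy]-3-(3-methylbut-2-en-1-yl)-4-{6-[tri(propan-2-yl)silyloxy]-1-benzofuran-2-yl}benzoate | COC(=O)c1c(OC(C)(C)C#C)cc(-c2cc3ccc(O[Si](C(C)C)(C(C)C)C(C)C)cc3o2)c(CC=C(C)C)c1O
F0 | step 7 | none | none
F2 | step 5 | tributyl{6-[tri(propan-2-yl)silyloxy]-1-benzofuran-2-yl}stannane | CCCC[Sn](CCCC)(CCCC)c1cc2ccc(O[Si](C(C)C)(C(C)C)C(C)C)cc2o1
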